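# Proposed total synthesis of fisetinidol-(4β→6)-catechin (22)

Flavan numbering is used throughout: the upper unit has rings A, C and B, the lower catechin unit has rings D, F and E. Compounds are numbered 1–22 as they appear in the steps.

## Analysis of the target

The target 22 is a biflavanoid in which an upper 5-deoxyflavan-3-ol (rings A, C, B) is bonded through C4 of ring C to C6 of ring D of a lower catechin unit (rings D, F, E). It has five stereocentres: C2, C3 and C4 of ring C are 2R,3S,4R (2,3-trans and 3,4-cis), and C2 and C3 of ring F are the 2R,3S pair of natural (+)-catechin. The nine free hydroxyl groups, among them two catechols and the phloroglucinol-type ring D, make the final compound prone to air oxidation under basic conditions, and the doubly benzylic C4–C6(D) bond to an electron-rich arene is open to acid cleavage. The classical coupling of a flavan-4-yl cation with catechin fails on two counts: it attacks C8(D) in preference to C6(D), and with a 2,3-trans upper unit the arene enters trans to the C3 oxygen, so the 3,4-cis isomer is the minor one. In addition, the three contiguous centres of ring C must be set in the right absolute sense relative to a lower unit that is bought as a single enantiomer. The plan rests on the aryl ether bond O1–C8a of ring C: it joins the C2 oxygen to ring A and involves none of C2, C3 and C4, so ring C can be closed there after the whole triad has been fixed in an open chain.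

## Retrosynthetic reasoning

**22 from 21.** All nine hydroxyl groups are masked as benzyl ethers, and C8(D) carries a chlorine that served to direct functionalisation to C6(D). Benzyl ethers survive organomagnesium reagents, hydrides and hot carbonate base, and they leave without acid. The chlorine is inert to magnesium and copper and falls in the same hydrogenolysis. One final operation therefore takes 21 to 22.

**21 from 20 (key disconnection).** The bond O1–C8a of ring C is cut. It is the only ring C bond that is neither attached to a stereocentre carbon on both sides nor part of the carbon skeleton. Cutting it gives the open-chain alcohol 20, in which ring A is a 2-bromoaryl group on C4. The forward reaction is an intramolecular copper-catalysed O-arylation of the C2 alkoxide. It must choose the ring A bromide over the ring D chloride and form the six-membered ether only; the second point is secured because the C3 oxygen is already a benzyl ether.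

**20 from 19.** Working out the 2,3-trans ring geometry shows that the C2 and C3 oxygens of 20 are anti in the zigzag chain ring B–C2–C3–C4. A hydride delivered to the α-benzyloxy ketone 19 under chelate control gives exactly this anti relation. A chelate-controlled aryl addition to the aldehyde 15 would give the syn isomer, so the carbinol is set by reduction and not by addition.

**19 from 15 and 16.** The bond from C2 to ring B is cut. The Grignard reagent 17, made from bromide 16, adds to aldehyde 15 without need for selectivity to give alcohol 18, and oxidation gives 19. Ring B thus enters late and from a simple building block.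

**15 from 12 through 14 and 13.** The aldehyde carbon of 15 is the primary carbinol of diol 12. The two hydroxyl groups of 12 are told apart through the benzylidene acetal 13, whose regioselective reductive opening gives 14. This one operation puts the required benzyl group on the C3 oxygen and frees the primary alcohol for oxidation.

**12 from 5 and 10.** The C4–C6(D) bond is cut. The nucleophile is the ring D arylmagnesium species 11, generated from iodide 10, so the site of attachment on ring D is fixed by the position of the iodine and not by arene nucleophilicity. The electrophile is the trans-epoxy alcohol 5. Opening at its benzylic carbon with inversion sets C4, while C3 is already present in the epoxide; the trans-epoxide plus inversion translates into the 3,4-cis relation of the flavan. The forward reaction has to be regioselective for the benzylic carbon and must leave the ring A bromide untouched.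

**5 from 4, 3, 2 and 1.** The epoxide comes from an asymmetric epoxidation of the (E)-allylic alcohol 4, which sets both C3 and (before inversion) C4 in absolute terms. Alcohol 4 is reached from aldehyde 1 by phenol benzylation (2), two-carbon olefination (3) and ester reduction.

**10 from 9, 8, 7 and 6.** The whole lower unit, with rings D, F, E and both of its stereocentres, comes from (+)-catechin 6. Perbenzylation in two stages (7, 8) is followed by chlorination at the more reactive C8 (9) and iodination at the only position left, C6 (10).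

## Alternatives that were turned down

**Alternative 1: ring F closed onto a ring D aryne.** The cuts are O1(F)–C8a(D) and C4(F)–C4a(D). The partners would be the ortho-silylaryl triflate A2, which already carries the complete upper flavan on C6(D), and the open-chain hydroxy ester A3. In the forward step, fluoride with a carbonate base would unmask the aryne between C4a(D) and C8a(D). The alkoxide of A3 would add at C8a(D), the carbon remote from the C5 ether, and the aryl anion at C4a(D) would attack the ester to give the flavan-4-one A1.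

- For: two bonds and ring F form in one operation, the aryne polarity places the oxygen correctly, and no halogen blocker is needed. On bonds formed per step it is stronger than the chosen route.
- Against: A2 is a hexasubstituted benzene that can only be made once the upper unit with its 3,4-cis triad is attached, so the hardest stereochemical problem is not addressed.
- Against: the lower unit, which 6 supplies complete, would be built from small pieces.
- Against: A1 is a β-aryloxy ketone with an acidic C3(F) hydrogen. Under the basic conditions of its own formation, ring opening to a chalcone and reclosure would endanger C2(F) and C3(F).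
- Against: the C4(F) carbonyl must afterwards be taken down to a methylene group in further redox steps.

The chosen route forms only one bond in its key step, but no stereocentre is ever at an epimerisable oxidation level during or after ring closure.

**Alternative 2: ring D assembled last by Danheiser benzannulation.** The cuts are C5(D)–C6(D) and C7(D)–C8(D). The partners would be the 4-(siloxyethynyl)flavan A5 and the bicyclic 3-alkoxycyclobutenone A6, in which ring F is already fused. On heating, A6 would open to a vinylketene and add to the alkyne of A5; 4π opening and 6π closure of the resulting vinylcyclobutenone would give the phenol A4, with a free C5 hydroxyl and a C7 silyl ether.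

- For: it is the most convergent plan, with two carbon–carbon bonds and an aromatic ring made in a reagent-free step. The alkyne carbon becomes C6(D), so the linkage position is fixed by construction. On this point it is stronger than the chosen route, which needs two halogenations and a final dechlorination.
- Against: A5 requires an sp carbon cis to the C3 oxygen on a 2,3-trans flavan. This is the same 3,4-cis problem, now with a moisture-sensitive siloxyalkyne that would have to be made from a hindered ester.
- Against: A6, a strained enol ether cyclobutenone with two stereocentres, has no short preparation.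

The chosen route offers acyclic control of the triad and a four-step access to the entire lower unit from 6.

**Alternative 3: ring F by metathesis on a symmetric ring D.** The cut is C3(F)=C4(F). The diene A8 carries a vinyl group on C4a(D) and an (S)-1-arylallyl ether on the C8a(D) oxygen. It would come from the phenol A9, whose ring D is symmetric about the C6–C8a axis. The second-generation Grubbs catalyst would join the two vinyl groups and give the 2H-chromene A7.

- For: ring-closing metathesis to 2H-chromenes is mild and dependable, and the symmetry of A9 removes the 6-versus-8 question without a blocking group. In that respect it is as good as or better than the chosen route.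
- Against: the C3(F) oxygen has to be added afterwards. Hydroboration anti to ring E should give the 2,3-trans alcohol, but this adds steps after the key step.
- Against: the 1-arylallyl aryl ether of an electron-rich arene is prone to ionisation and Claisen rearrangement, which puts C2(F) at risk. Its formation from the hindered phenol A9 with clean stereochemistry is doubtful.
- Against: the upper unit with its triad must again be in place before the key step.

The chosen route builds nothing of the lower unit and sets all three upper centres by open-chain reactions with well-understood stereocontrol.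

Key step: step 16

## Remarks before the steps

- Names: Bn = benzyl; ArA = 4-(benzyloxy)-2-bromophenyl; ArD = (2R,3S)-3,5,7-tris(benzyloxy)-2-[3,4-bis(benzyloxy)phenyl]-8-chlorochroman-6-yl.
- Chemistry: alkoxide and phenoxide salts formed by simple deprotonation are treated as forms of the parent compound and carry no number.
- Chemistry: 13 and 18 are carried as epimer mixtures at a centre that the following step destroys.
- Chemistry: the descriptor of C4 changes from S (12 to 20) to R (21, 22) only because ring A exchanges bromine for oxygen; the spatial arrangement is unchanged.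

## Steps

Step 1
Reactants: 1 2-bromo-4-hydroxybenzaldehyde
Product: 2 4-(benzyloxy)-2-bromobenzaldehyde
Conditions: BnBr (1.1 equiv), K2CO3, DMF, rt
Reagents that add atoms: benzyl bromide, BrCc1ccccc1
Why: Williamson etherification of an acidic para-formyl phenol; carbonate base leaves the aldehyde and the aryl bromide untouched.

Step 2
Reactants: 2 4-(benzyloxy)-2-bromobenzaldehyde
Product: 3 ethyl (E)-3-[4-(benzyloxy)-2-bromophenyl]prop-2-enoate
Conditions: (EtO)2P(O)CH2CO2Et, NaH, THF, 0 °C → rt
Reagents that add atoms: triethyl phosphonoacetate, CCOC(=O)CP(=O)(OCC)OCC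
Why: Horner–Wadsworth–Emmons olefination of an aromatic aldehyde with a stabilised phosphonate anion, which should give the (E)-cinnamate.

Step 3
Reactants: 3 ethyl (E)-3-[4-(benzyloxy)-2-bromophenyl]prop-2-enoate
Product: 4 (E)-3-[4-(benzyloxy)-2-bromophenyl]prop-2-en-1-ol
Conditions: iBu2AlH (2.2 equiv), CH2Cl2, −78 °C; aq. potassium sodium tartrate
Reagents that add atoms: none
Why: 1,2-reduction of the unsaturated ester by the aluminium hydride at low temperature gives the allylic alcohol; aryl bromide and benzyl ether are inert.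

Step 4
Reactants: 4 (E)-3-[4-(benzyloxy)-2-bromophenyl]prop-2-en-1-ol
Product: 5 [(2R,3R)-3-[4-(benzyloxy)-2-bromophenyl]oxiran-2-yl]methanol
Conditions: Ti(OiPr)4 (10 mol%), D-(−)-diisopropyl tartrate (12 mol%), tBuOOH (2 equiv, in decane), 4 Å MS, CH2Cl2, −20 °C; NaOH/brine work-up
Reagents that add atoms: tert-butyl hydroperoxide, CC(C)(C)OO
Why: Sharpless asymmetric epoxidation of an (E)-3-aryl allylic alcohol; the D-(−)-tartrate complex delivers oxygen to the face that gives the (2R,3R)-epoxy alcohol (the L-(+)-ligand gives 2S,3S), so both epoxide centres are set by the ligand. Catalytic titanium with sieves and a non-acidic work-up limit Lewis acid exposure of the electron-rich benzylic epoxide.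

Step 5
Reactants: 6 (+)-catechin
Product: 7 (2R,3S)-5,7-bis(benzyloxy)-2-[3,4-bis(benzyloxy)phenyl]chroman-3-ol (tetra-O-benzylcatechin)
Conditions: BnBr (4.4 equiv), K2CO3, DMF, 0 °C → rt
Reagents that add atoms: benzyl bromide, BrCc1ccccc1
Why: Williamson etherification; carbonate deprotonates only the four phenols, so the secondary alcohol stays free and the mild base should not epimerise C2.

Step 6
Reactants: 7 (2R,3S)-5,7-bis(benzyloxy)-2-[3,4-bis(benzyloxy)phenyl]chroman-3-ol
Product: 8 (2R,3S)-3,5,7-tris(benzyloxy)-2-[3,4-bis(benzyloxy)phenyl]chromane (penta-O-benzylcatechin)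
Conditions: NaH, BnBr, Bu4NI (cat.), THF/DMF, 0 °C → rt
Reagents that add atoms: benzyl bromide, BrCc1ccccc1
Why: Williamson etherification of the secondary alkoxide; with all phenols already capped, base-induced opening of ring F through a quinone methide is not possible.

Step 7
Reactants: 8 (2R,3S)-3,5,7-tris(benzyloxy)-2-[3,4-bis(benzyloxy)phenyl]chromane
Product: 9 (2R,3S)-3,5,7-tris(benzyloxy)-2-[3,4-bis(benzyloxy)phenyl]-8-chlorochromane
Conditions: NCS (1.05 equiv), CH2Cl2, −20 °C → rt
Reagents that add atoms: N-chlorosuccinimide, ClN1C(=O)CCC1=O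
Why: Electrophilic aromatic halogenation of the tri-oxygenated ring D; C8, between O1 and the C7 ether, is the position at which N-halosuccinimides attack O-alkylated flavan-3-ols, and one equivalent at low temperature should keep C6 free.

Step 8
Reactants: 9 (2R,3S)-3,5,7-tris(benzyloxy)-2-[3,4-bis(benzyloxy)phenyl]-8-chlorochromane
Product: 10 (2R,3S)-3,5,7-tris(benzyloxy)-2-[3,4-bis(benzyloxy)phenyl]-8-chloro-6-iodochromane
Conditions: NIS (1.2 equiv), CF3CO2H (10 mol%), CH2Cl2, 0 °C → rt, dark
Reagents that add atoms: N-iodosuccinimide, IN1C(=O)CCC1=O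
Why: Electrophilic aromatic iodination at C6, the only open position of ring D and still activated by two ortho ether oxygens; the dialkoxy ring E is much less nucleophilic.

Step 9
Reactants: 10 (2R,3S)-3,5,7-tris(benzyloxy)-2-[3,4-bis(benzyloxy)phenyl]-8-chloro-6-iodochromane; 5 [(2R,3R)-3-[4-(benzyloxy)-2-bromophenyl]oxiran-2-yl]methanol
Product: 12 (2S,3S)-3-ArA-3-ArD-propane-1,2-diol, via ring D arylmagnesium chloride 11 (not isolated)
Conditions: 10, iPrMgCl·LiCl (1.0 equiv), THF, −20 → 0 °C; CuI (15 mol%), −40 °C; 5 (1.3 equiv, first deprotonated by iPrMgCl, THF, −40 °C); −40 → 0 °C; aq. NH4Cl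
Reagents that add atoms: none
Why: Iodine–magnesium exchange is selective for the iodide over the aryl chloride, and the bromide-bearing partner is added only after the exchange is complete. Under copper catalysis the aryl Grignard reagent opens the 3-aryl-2,3-epoxy alcohol at its benzylic carbon in an SN2 manner, which inverts that carbon and gives the (3S)-diarylmethine; the carbinol carbon keeps its configuration and is 2S in 12 by a priority change only.

Step 10
Reactants: 12 (2S,3S)-3-ArA-3-ArD-propane-1,2-diol
Product: 13 (4S)-4-[(S)-ArA(ArD)methyl]-2-phenyl-1,3-dioxolane (both epimers at C2 of the dioxolane)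
Conditions: PhCH(OMe)2, camphorsulfonic acid (5 mol%), CH2Cl2, rt
Reagents that add atoms: benzaldehyde dimethyl acetal, COC(OC)c1ccccc1
Why: Acid-catalysed transacetalisation of a terminal 1,2-diol to the benzylidene acetal; the catalytic acid at room temperature should not ionise the diarylmethine carbon.

Step 11
Reactants: 13 (4S)-4-[(S)-ArA(ArD)methyl]-2-phenyl-1,3-dioxolane
Product: 14 (2S,3S)-2-(benzyloxy)-3-ArA-3-ArD-propan-1-ol
Conditions: iBu2AlH (4 equiv), CH2Cl2, −78 → 0 °C; aq. potassium sodium tartrate
Reagents that add atoms: none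
Why: Regioselective reductive opening of a benzylidene acetal: the aluminium Lewis acid binds the less hindered primary oxygen and breaks its acetal bond, and hydride then reduces the oxocarbenium ion on the secondary oxygen. The benzyl group therefore ends on the oxygen next to the bulky diarylmethyl group and the primary alcohol is set free.

Step 12
Reactants: 14 (2S,3S)-2-(benzyloxy)-3-ArA-3-ArD-propan-1-ol
Product: 15 (2S,3S)-2-(benzyloxy)-3-ArA-3-ArD-propanal
Conditions: Dess–Martin periodinane, NaHCO3, CH2Cl2, 0 °C → rt
Reagents that add atoms: none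
Why: Dess–Martin oxidation of a primary alcohol under buffered, non-basic conditions, which should leave the α-alkoxy stereocentre intact.

Step 13
Reactants: 15 (2S,3S)-2-(benzyloxy)-3-ArA-3-ArD-propanal; 16 4-bromo-1,2-bis(benzyloxy)benzene
Product: 18 (2S,3S)-2-(benzyloxy)-1-[3,4-bis(benzyloxy)phenyl]-3-ArA-3-ArD-propan-1-ol (both C1 epimers), via 3,4-bis(benzyloxy)phenylmagnesium bromide 17 (not isolated)
Conditions: 16, Mg, I2 (cat.), THF, 40 °C; then 15, THF, −78 → −20 °C; aq. NH4Cl
Reagents that add atoms: none
Why: Grignard formation and 1,2-addition to the aldehyde; the reagent has no β-hydrogen, the ring A bromide does not exchange at this temperature, and no facial selectivity is needed because the carbinol is oxidised next.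

Step 14
Reactants: 18 (2S,3S)-2-(benzyloxy)-1-[3,4-bis(benzyloxy)phenyl]-3-ArA-3-ArD-propan-1-ol
Product: 19 (2S,3S)-2-(benzyloxy)-1-[3,4-bis(benzyloxy)phenyl]-3-ArA-3-ArD-propan-1-one
Conditions: Dess–Martin periodinane, NaHCO3, CH2Cl2, rt
Reagents that add atoms: none
Why: Dess–Martin oxidation of a secondary benzylic alcohol to the aryl ketone; both epimers of 18 converge on one compound.

Step 15
Reactants: 19 (2S,3S)-2-(benzyloxy)-1-[3,4-bis(benzyloxy)phenyl]-3-ArA-3-ArD-propan-1-one
Product: 20 (1R,2S,3S)-2-(benzyloxy)-1-[3,4-bis(benzyloxy)phenyl]-3-ArA-3-ArD-propan-1-ol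
Conditions: Zn(BH4)2, Et2O/CH2Cl2, −40 → 0 °C; aq. NH4Cl
Reagents that add atoms: none
Why: Chelation-controlled (Cram chelate) reduction: zinc bridges the carbonyl and the α-benzyloxy oxygen in a five-membered chelate, and hydride attacks the face opposite to the bulky diarylmethyl group. This should give the anti (1R) alcohol, which corresponds to the 2,3-trans flavan.

Step 16
Reactants: 20 (1R,2S,3S)-2-(benzyloxy)-1-[3,4-bis(benzyloxy)phenyl]-3-ArA-3-ArD-propan-1-ol
Product: 21 (2R,3S,4R)-3,7-bis(benzyloxy)-2-[3,4-bis(benzyloxy)phenyl]-4-ArD-chromane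
Conditions: CuI (20 mol%), 3,4,7,8-tetramethyl-1,10-phenanthroline (40 mol%), Cs2CO3 (2 equiv), 4 Å MS, toluene, 110 °C, Ar
Reagents that add atoms: none
Why: Cs2CO3 turns the C2 hydroxyl into its caesium alkoxide, which replaces iodide on the phenanthroline-bound monovalent copper to give a copper alkoxide. The ring A carbon–bromine bond, held close by the three-carbon tether, is then activated at this centre (formally through trivalent copper), and carbon–oxygen reductive elimination forms O1–C8a and returns the catalyst. The closest known reaction type is the Ullmann-type copper-catalysed etherification of aryl halides with aliphatic alcohols, whose intramolecular form is an established way from 3-(2-halophenyl)propanols, secondary ones included, to chromans. Ring C closes in a 6-exo sense at the aromatic carbon C8a, through a half-chair in which ring B and the C3 benzyloxy group are pseudo-equatorial and the ring D substituent on C4 is pseudo-axial, the arrangement a 2,3-trans-3,4-cis 4-arylflavan prefers. No stereocentre is formed and no bond to C2, C3 or C4 is broken, so the alcohol oxygen is arylated with retention and the triad of 20 should arrive unchanged in 21. The step needs chemoselectivity: the ring A bromide reacts with copper far more readily than the C8(D) chloride, which is flanked by two ortho oxygens and cannot reach the alkoxide within the molecule, and the benzyl group on the C3 oxygen rules out the five-membered dihydrobenzofuran. Oxidation of the benzylic alkoxide with loss of bromine, the main competing path, is less favoured at copper than at palladium and has to compete with a fast intramolecular bond formation.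

Step 17
Reactants: 21 (2R,3S,4R)-3,7-bis(benzyloxy)-2-[3,4-bis(benzyloxy)phenyl]-4-ArD-chromane
Product: 22 (2R,3S,4R)-2-(3,4-dihydroxyphenyl)-4-[(2R,3S)-2-(3,4-dihydroxyphenyl)-3,5,7-trihydroxychroman-6-yl]chromane-3,7-diol (fisetinidol-(4β→6)-catechin)
Conditions: H2 (1 atm), Pd(OH)2/C, Et3N (3 equiv), THF/MeOH, rt; filtration under Ar, AcOH, Sephadex LH-20
Reagents that add atoms: none
Why: Catalytic hydrogenolysis removes the nine benzyl ethers, and the same palladium surface reduces the aryl chloride in the presence of the amine, which also traps HCl and so protects the acid-labile C4–C6(D) bond. No stereocentre is touched.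

## Compound list

1 | 2-bromo-4-hydroxybenzaldehyde | O=Cc1ccc(O)cc1Br | starting material
2 | 4-(benzyloxy)-2-bromobenzaldehyde | O=Cc1ccc(OCc2ccccc2)cc1Br | intermediate
3 | ethyl (E)-3-[4-(benzyloxy)-2-bromophenyl]prop-2-enoate | CCOC(=O)/C=C/c1ccc(OCc2ccccc2)cc1Br | intermediate
4 | (E)-3-[4-(benzyloxy)-2-bromophenyl]prop-2-en-1-ol | OC/C=C/c1ccc(OCc2ccccc2)cc1Br | intermediate
5 | [(2R,3R)-3-[4-(benzyloxy)-2-bromophenyl]oxiran-2-yl]methanol | OC[C@H]1O[C@@H]1c1ccc(OCc2ccccc2)cc1Br | intermediate
6 | (+)-catechin, (2R,3S) | O[C@H]1Cc2c(O)cc(O)cc2O[C@@H]1c1ccc(O)c(O)c1 | starting material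
7 | (2R,3S)-5,7-bis(benzyloxy)-2-[3,4-bis(benzyloxy)phenyl]chroman-3-ol | O[C@H]1Cc2c(OCc3ccccc3)cc(OCc3ccccc3)cc2O[C@@H]1c1ccc(OCc2ccccc2)c(OCc2ccccc2)c1 | intermediate
8 | (2R,3S)-3,5,7-tris(benzyloxy)-2-[3,4-bis(benzyloxy)phenyl]chromane | c1ccccc1CO[C@H]1Cc2c(OCc3ccccc3)cc(OCc3ccccc3)cc2O[C@@H]1c1ccc(OCc2ccccc2)c(OCc2ccccc2)c1 | intermediate
9 | (2R,3S)-3,5,7-tris(benzyloxy)-2-[3,4-bis(benzyloxy)phenyl]-8-chlorochromane | c1ccccc1CO[C@H]1Cc2c(OCc3ccccc3)cc(OCc3ccccc3)c(Cl)c2O[C@@H]1c1ccc(OCc2ccccc2)c(OCc2ccccc2)c1 | intermediate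
10 | (2R,3S)-3,5,7-tris(benzyloxy)-2-[3,4-bis(benzyloxy)phenyl]-8-chloro-6-iodochromane | c1ccccc1CO[C@H]1Cc2c(OCc3ccccc3)c(I)c(OCc3ccccc3)c(Cl)c2O[C@@H]1c1ccc(OCc2ccccc2)c(OCc2ccccc2)c1 | intermediate
11 | [(2R,3S)-3,5,7-tris(benzyloxy)-2-[3,4-bis(benzyloxy)phenyl]-8-chlorochroman-6-yl]magnesium chloride (LiCl adduct, formed in the flask) | c1ccccc1CO[C@H]1Cc2c(OCc3ccccc3)c([Mg]Cl)c(OCc3ccccc3)c(Cl)c2O[C@@H]1c1ccc(OCc2ccccc2)c(OCc2ccccc2)c1 | intermediate
12 | (2S,3S)-3-[4-(benzyloxy)-2-bromophenyl]-3-[(2R,3S)-3,5,7-tris(benzyloxy)-2-[3,4-bis(benzyloxy)phenyl]-8-chlorochroman-6-yl]propane-1,2-diol | OC[C@@H](O)[C@H](c1ccc(OCc9ccccc9)cc1Br)c5c(OCc9ccccc9)c(Cl)c6c(c5OCc9ccccc9)C[C@H](OCc9ccccc9)[C@@H](c4ccc(OCc9ccccc9)c(OCc9ccccc9)c4)O6 | intermediate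
13 | (4S)-4-[(S)-[4-(benzyloxy)-2-bromophenyl][(2R,3S)-3,5,7-tris(benzyloxy)-2-[3,4-bis(benzyloxy)phenyl]-8-chlorochroman-6-yl]methyl]-2-phenyl-1,3-dioxolane, both epimers at the acetal carbon | C1(c9ccccc9)OC[C@@H](O1)[C@H](c1ccc(OCc9ccccc9)cc1Br)c5c(OCc9ccccc9)c(Cl)c6c(c5OCc9ccccc9)C[C@H](OCc9ccccc9)[C@@H](c4ccc(OCc9ccccc9)c(OCc9ccccc9)c4)O6 | intermediate
14 | (2S,3S)-2-(benzyloxy)-3-[4-(benzyloxy)-2-bromophenyl]-3-[(2R,3S)-3,5,7-tris(benzyloxy)-2-[3,4-bis(benzyloxy)phenyl]-8-chlorochroman-6-yl]propan-1-ol | OC[C@@H](OCc9ccccc9)[C@H](c1ccc(OCc9ccccc9)cc1Br)c5c(OCc9ccccc9)c(Cl)c6c(c5OCc9ccccc9)C[C@H](OCc9ccccc9)[C@@H](c4ccc(OCc9ccccc9)c(OCc9ccccc9)c4)O6 | intermediate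
15 | (2S,3S)-2-(benzyloxy)-3-[4-(benzyloxy)-2-bromophenyl]-3-[(2R,3S)-3,5,7-tris(benzyloxy)-2-[3,4-bis(benzyloxy)phenyl]-8-chlorochroman-6-yl]propanal | O=C[C@@H](OCc9ccccc9)[C@H](c1ccc(OCc9ccccc9)cc1Br)c5c(OCc9ccccc9)c(Cl)c6c(c5OCc9ccccc9)C[C@H](OCc9ccccc9)[C@@H](c4ccc(OCc9ccccc9)c(OCc9ccccc9)c4)O6 | intermediate
16 | 4-bromo-1,2-bis(benzyloxy)benzene | Brc1ccc(OCc2ccccc2)c(OCc2ccccc2)c1 | starting material
17 | 3,4-bis(benzyloxy)phenylmagnesium bromide (formed in the flask) | Br[Mg]c1ccc(OCc2ccccc2)c(OCc2ccccc2)c1 | intermediate
18 | (2S,3S)-2-(benzyloxy)-1-[3,4-bis(benzyloxy)phenyl]-3-[4-(benzyloxy)-2-bromophenyl]-3-[(2R,3S)-3,5,7-tris(benzyloxy)-2-[3,4-bis(benzyloxy)phenyl]-8-chlorochroman-6-yl]propan-1-ol, both C1 epimers | OC(c3ccc(OCc9ccccc9)c(OCc9ccccc9)c3)[C@@H](OCc9ccccc9)[C@H](c1ccc(OCc9ccccc9)cc1Br)c5c(OCc9ccccc9)c(Cl)c6c(c5OCc9ccccc9)C[C@H](OCc9ccccc9)[C@@H](c4ccc(OCc9ccccc9)c(OCc9ccccc9)c4)O6 | intermediate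
19 | (2S,3S)-2-(benzyloxy)-1-[3,4-bis(benzyloxy)phenyl]-3-[4-(benzyloxy)-2-bromophenyl]-3-[(2R,3S)-3,5,7-tris(benzyloxy)-2-[3,4-bis(benzyloxy)phenyl]-8-chlorochroman-6-yl]propan-1-one | O=C(c3ccc(OCc9ccccc9)c(OCc9ccccc9)c3)[C@@H](OCc9ccccc9)[C@H](c1ccc(OCc9ccccc9)cc1Br)c5c(OCc9ccccc9)c(Cl)c6c(c5OCc9ccccc9)C[C@H](OCc9ccccc9)[C@@H](c4ccc(OCc9ccccc9)c(OCc9ccccc9)c4)O6 | intermediate
20 | (1R,2S,3S)-2-(benzyloxy)-1-[3,4-bis(benzyloxy)phenyl]-3-[4-(benzyloxy)-2-bromophenyl]-3-[(2R,3S)-3,5,7-tris(benzyloxy)-2-[3,4-bis(benzyloxy)phenyl]-8-chlorochroman-6-yl]propan-1-ol | O[C@H](c3ccc(OCc9ccccc9)c(OCc9ccccc9)c3)[C@@H](OCc9ccccc9)[C@H](c1ccc(OCc9ccccc9)cc1Br)c5c(OCc9ccccc9)c(Cl)c6c(c5OCc9ccccc9)C[C@H](OCc9ccccc9)[C@@H](c4ccc(OCc9ccccc9)c(OCc9ccccc9)c4)O6 | intermediate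
21 | (2R,3S,4R)-3,7-bis(benzyloxy)-2-[3,4-bis(benzyloxy)phenyl]-4-[(2R,3S)-3,5,7-tris(benzyloxy)-2-[3,4-bis(benzyloxy)phenyl]-8-chlorochroman-6-yl]chromane | c9ccccc9COc1ccc2c(c1)O[C@H](c3ccc(OCc9ccccc9)c(OCc9ccccc9)c3)[C@@H](OCc9ccccc9)[C@H]2c5c(OCc9ccccc9)c(Cl)c6c(c5OCc9ccccc9)C[C@H](OCc9ccccc9)[C@@H](c4ccc(OCc9ccccc9)c(OCc9ccccc9)c4)O6 | intermediate
22 | (2R,3S,4R)-2-(3,4-dihydroxyphenyl)-4-[(2R,3S)-2-(3,4-dihydroxyphenyl)-3,5,7-trihydroxychroman-6-yl]chromane-3,7-diol | Oc1ccc2c(c1)O[C@H](c1ccc(O)c(O)c1)[C@@H](O)[C@H]2c1c(O)cc2c(c1O)C[C@H](O)[C@@H](c1ccc(O)c(O)c1)O2 | target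

## Step count and least certain steps

Total: 17 steps. Longest linear sequence: 13 steps (from 6 through steps 5 to 17; the branch from 1 through steps 1 to 4 and 9 to 17 is equally long).

**Step 16 (key step).** The most likely failure is slow activation of the electron-rich, ortho-branched bromide by a copper centre that carries a hindered secondary alkoxide. Hydrodebromination, or oxidation of the benzylic alkoxide to the ketone (which would also open a path to epimerisation at C2), could then take over. The fallback changes the metal and the order of elementary steps. Starting again from 20, a palladium-catalysed Buchwald–Hartwig etherification (Pd(OAc)2, a bulky di-tert-butyl biaryl phosphine, Cs2CO3, toluene, 70–90 °C) has zerovalent palladium insert into the carbon–bromine bond first, whatever the bulk of the alkoxide, and the bulky ligand then drives carbon–oxygen reductive elimination. It returns directly to 21 and makes no new compound (F0).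

**Step 9.** Three processes threaten this step:
- attack at the non-benzylic epoxide carbon;
- magnesium-halide-induced ionisation or rearrangement of the electron-rich epoxide, with loss of stereochemical integrity at C4;
- slow SN2 attack of a di-ortho-substituted aryl nucleophile on a carbon that bears an ortho-bromoaryl group, which would give bromine–magnesium exchange on ring A time to compete.

The fallback gives up the organometallic. The chloride 9, whose only open ring D position is C6, is used as the arene nucleophile in a Friedel–Crafts opening of 5 at the benzylic carbon, in hexafluoroisopropanol or with BF3·OEt2 at −78 °C, where a tight ion pair should still give inversion. It sets out from 9 and 5 and returns at 12 with no new compound (F0).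

**Step 4.** The para-alkoxyaryl epoxide may be opened or oligomerised by the titanium Lewis acid or on work-up, and the ortho substituent may lower the enantioselectivity. The fallback avoids Lewis acids. From 4, silylation (tBuMe2SiCl, imidazole) gives the allyl silyl ether F1. Shi epoxidation with the D-fructose-derived ketone and KHSO5 under K2CO3 buffer, which gives R,R-epoxides from trans-alkenes, gives the epoxy silyl ether F2. Bu4NF then returns to 5.

**Step 7.** Chlorination may be less position-selective than the well-behaved bromination, with attack at C6 or double halogenation. The fallback starts from 8: NBS gives the 8-bromide F3, bromine–lithium exchange (nBuLi, THF, −78 °C) gives the 8-lithio compound F4, and a quench with C2Cl6 returns to 9.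

**Step 11.** The reductive opening may go the wrong way round (benzyl on the primary oxygen) or stall because of crowding around the acetal. The fallback uses temporary protection instead, starting from 12. Tritylation of the primary hydroxyl (TrCl, pyridine) gives the trityl ether F5, benzylation (NaH, BnBr) gives the benzyl trityl diether F6, and mild acid (TsOH, MeOH/CH2Cl2) returns to 14.

**Step 17.** Hydrodechlorination of the hindered C8(D) chloride may remain incomplete, the amine may slow benzyl ether cleavage, and the free nonaphenol may oxidise in air in the presence of base. The fallback separates the two tasks. From 21, a homogeneous palladium-catalysed transfer hydrodechlorination (Pd(OAc)2, bulky biaryl phosphine, HCO2Na, DMF, 100 °C) gives the chlorine-free nonabenzyl ether F7. Neutral hydrogenolysis (H2, Pd(OH)2/C, THF/MeOH, no amine) then returns to 22.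

## Further compounds

F0 | step 16 | none | none
F0 | step 9 | none | none
F1 | step 4 | tert-butyl{[(E)-3-[4-(benzyloxy)-2-bromophenyl]prop-2-en-1-yl]oxy}dimethylsilane | CC(C)(C)[Si](C)(C)OC/C=C/c1ccc(OCc2ccccc2)cc1Br
F2 | step 4 | tert-butyl{[(2R,3R)-3-[4-(benzyloxy)-2-bromophenyl]oxiran-2-yl]methoxy}dimethylsilane | CC(C)(C)[Si](C)(C)OC[C@H]1O[C@@H]1c1ccc(OCc2ccccc2)cc1Br
F3 | step 7 | (2R,3S)-3,5,7-tris(benzyloxy)-2-[3,4-bis(benzyloxy)phenyl]-8-bromochromane | c1ccccc1CO[C@H]1Cc2c(OCc3ccccc3)cc(OCc3ccccc3)c(Br)c2O[C@@H]1c1ccc(OCc2ccccc2)c(OCc2ccccc2)c1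
F4 | step 7 | [(2R,3S)-3,5,7-tris(benzyloxy)-2-[3,4-bis(benzyloxy)phenyl]chroman-8-yl]lithium | c1ccccc1CO[C@H]1Cc2c(OCc3ccccc3)cc(OCc3ccccc3)c([Li])c2O[C@@H]1c1ccc(OCc2ccccc2)c(OCc2ccccc2)c1
F5 | step 11 | (2S,3S)-3-[4-(benzyloxy)-2-bromophenyl]-3-[(2R,3S)-3,5,7-tris(benzyloxy)-2-[3,4-bis(benzyloxy)phenyl]-8-chlorochroman-6-yl]-1-(trityloxy)propan-2-ol | C(c9ccccc9)(c9ccccc9)(c9ccccc9)OC[C@@H](O)[C@H](c1ccc(OCc9ccccc9)cc1Br)c5c(OCc9ccccc9)c(Cl)c6c(c5OCc9ccccc9)C[C@H](OCc9ccccc9)[C@@H](c4ccc(OCc9ccccc9)c(OCc9ccccc9)c4)O6
F6 | step 11 | (2R,3S)-3,5,7-tris(benzyloxy)-6-[(1S,2S)-2-(benzyloxy)-1-[4-(benzyloxy)-2-bromophenyl]-3-(trityloxy)propyl]-2-[3,4-bis(benzyloxy)phenyl]-8-chlorochromane | C(c9ccccc9)(c9ccccc9)(c9ccccc9)OC[C@@H](OCc9ccccc9)[C@H](c1ccc(OCc9ccccc9)cc1Br)c5c(OCc9ccccc9)c(Cl)c6c(c5OCc9ccccc9)C[C@H](OCc9ccccc9)[C@@H](c4ccc(OCc9ccccc9)c(OCc9ccccc9)c4)O6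
F7 | step 17 | (2R,3S,4R)-3,7-bis(benzyloxy)-2-[3,4-bis(benzyloxy)phenyl]-4-[(2R,3S)-3,5,7-tris(benzyloxy)-2-[3,4-bis(benzyloxy)phenyl]chroman-6-yl]chromane | c9ccccc9COc1ccc2c(c1)O[C@H](c3ccc(OCc9ccccc9)c(OCc9ccccc9)c3)[C@@H](OCc9ccccc9)[C@H]2c5c(OCc9ccccc9)cc6c(c5OCc9ccccc9)C[C@H](OCc9ccccc9)[C@@H](c4ccc(OCc9ccccc9)c(OCc9ccccc9)c4)O6
A1 | alternative 1 | nona-O-benzyl dimer with ring F as the (2R,3R)-3-(benzyloxy)flavan-4-one | c9ccccc9COc1ccc2c(c1)O[C@H](c3ccc(OCc9ccccc9)c(OCc9ccccc9)c3)[C@@H](OCc9ccccc9)[C@H]2c5c(OCc9ccccc9)cc6c(c5OCc9ccccc9)C(=O)[C@H](OCc9ccccc9)[C@@H](c4ccc(OCc9ccccc9)c(OCc9ccccc9)c4)O6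
A2 | alternative 1 | 3,5-bis(benzyloxy)-4-[tetra-O-benzyl 2,3-trans-3,4-cis flavan-4-yl]-2-(trimethylsilyl)phenyl trifluoromethanesulfonate | c9ccccc9COc1ccc2c(c1)O[C@H](c3ccc(OCc9ccccc9)c(OCc9ccccc9)c3)[C@@H](OCc9ccccc9)[C@H]2c5c(OCc9ccccc9)cc(OS(=O)(=O)C(F)(F)F)c([Si](C)(C)C)c5OCc9ccccc9
A3 | alternative 1 | methyl (2R,3R)-2-(benzyloxy)-3-[3,4-bis(benzyloxy)phenyl]-3-hydroxypropanoate | COC(=O)[C@H](OCc9ccccc9)[C@@H](c4ccc(OCc9ccccc9)c(OCc9ccccc9)c4)O
A4 | alternative 2 | protected dimer with free C5(D) hydroxyl and C7(D) triisopropylsilyl ether | c9ccccc9COc1ccc2c(c1)O[C@H](c3ccc(OCc9ccccc9)c(OCc9ccccc9)c3)[C@@H](OCc9ccccc9)[C@H]2c5c(O[Si](C(C)C)(C(C)C)C(C)C)cc6c(c5O)C[C@H](OCc9ccccc9)[C@@H](c4ccc(OCc9ccccc9)c(OCc9ccccc9)c4)O6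
A5 | alternative 2 | tetra-O-benzyl 2,3-trans-3,4-cis flavan with a (triisopropylsiloxy)ethynyl group on C4 | c9ccccc9COc1ccc2c(c1)O[C@H](c3ccc(OCc9ccccc9)c(OCc9ccccc9)c3)[C@@H](OCc9ccccc9)[C@H]2C#CO[Si](C(C)C)(C(C)C)C(C)C
A6 | alternative 2 | (3R,4S)-4-(benzyloxy)-3-[3,4-bis(benzyloxy)phenyl]-2-oxabicyclo[4.2.0]oct-1(8)-en-7-one, either epimer at C6 | O=C1C=C2C1C[C@H](OCc9ccccc9)[C@@H](c4ccc(OCc9ccccc9)c(OCc9ccccc9)c4)O2
A7 | alternative 3 | protected dimer with ring F as the (2S)-2H-chromene (flav-3-ene) | c9ccccc9COc1ccc2c(c1)O[C@H](c3ccc(OCc9ccccc9)c(OCc9ccccc9)c3)[C@@H](OCc9ccccc9)[C@H]2c5c(OCc9ccccc9)cc6c(c5OCc9ccccc9)C=C[C@@H](c4ccc(OCc9ccccc9)c(OCc9ccccc9)c4)O6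
A8 | alternative 3 | ring D diene with a vinyl group on C4a(D) and an (S)-1-[3,4-bis(benzyloxy)phenyl]allyl ether on the C8a(D) oxygen | c9ccccc9COc1ccc2c(c1)O[C@H](c3ccc(OCc9ccccc9)c(OCc9ccccc9)c3)[C@@H](OCc9ccccc9)[C@H]2c5c(OCc9ccccc9)cc(O[C@H](c4ccc(OCc9ccccc9)c(OCc9ccccc9)c4)C=C)c(C=C)c5OCc9ccccc9
A9 | alternative 3 | 3,5-bis(benzyloxy)-4-[tetra-O-benzyl 2,3-trans-3,4-cis flavan-4-yl]phenol | c9ccccc9COc1ccc2c(c1)O[C@H](c3ccc(OCc9ccccc9)c(OCc9ccccc9)c3)[C@@H](OCc9ccccc9)[C@H]2c5c(OCc9ccccc9)cc(O)cc5OCc9ccccc9
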